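**Retrosynthetic overview**
- The last step unmasks the 4'-phenol from its tert-butyldimethylsilyl (TBS) ether, which keeps that phenol out of the O-allylation/Claisen chemistry.
- The C6 prenyl group comes from an aromatic Claisen rearrangement of the 5-O-(1,1-dimethylallyl) ether, made by palladium-catalysed O-allylation; C6 is the only free ortho position.
- The 2,2-dimethyl-2H-pyran ring comes from a formal [3+3] chromenylation (condensation, then oxa-6π closure) of a 5-substituted resorcinol with prenal at the carbon between the two hydroxyls.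
- The bibenzyl comes from a one-pot hydroboration/B-alkyl Suzuki coupling of a 4-silyloxystyrene with 5-bromoresorcinol.
- Ring order: both benzene rings are bought; the pyran ring is the only ring formed (step 2).

Assumption: the target has no stereocentre and no stereogenic double bond, so it is achiral and needs no enantiocontrol; compounds 1, 2, 3, 6 and 9 are taken as catalog items.

**Step 1**
Reactants: 1 tert-butyldimethyl(4-vinylphenoxy)silane; 2 9-borabicyclo[3.3.1]nonane (9-BBN, 0.5 M in THF); 3 5-bromobenzene-1,3-diol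
Product: 5 5-[2-(4-{[tert-butyl(dimethyl)silyl]oxy}phenyl)ethyl]benzene-1,3-diol, via alkylborane 4 (not isolated)
Conditions: 1, 9-BBN (1.1 equiv), THF, 0 °C → rt, 4 h; then 3, Pd(dppf)Cl2·CH2Cl2 (5 mol%), K3PO4 (3 M aq., 4 equiv), THF/DMF, 50 °C
Reagents that add atoms: none
Why: Anti-Markovnikov hydroboration of the styrene gives a primary B-alkyl-9-BBN that undergoes B-alkyl Suzuki–Miyaura coupling with the aryl bromide (the phenoxide oxygens are meta to bromine, so oxidative addition is not shut down), forming the saturated two-carbon bridge with no stereocentre.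

**Step 2**
Reactants: 5 the resorcinol from step 1; 6 3-methylbut-2-enal (prenal)
Product: 8 7-[2-(4-{[tert-butyl(dimethyl)silyl]oxy}phenyl)ethyl]-2,2-dimethyl-2H-chromen-5-ol, via ortho-quinone methide 7 (not isolated)
Conditions: 6 (1.1 equiv), ethylenediammonium diacetate (10 mol%), xylene, reflux, 6 h
Reagents that add atoms: 3-methylbut-2-enal (6), CC(C)=CC=O
Why: Ammonium-catalysed Knoevenagel-type condensation at the doubly activated carbon between the two hydroxyls gives a 1-oxatriene that closes by oxa-6π electrocyclization (formal [3+3] chromenylation, the regiochemistry by which olivetol and citral give cannabichromene); the two hydroxyls are equivalent, so only one chromenol can result and no stereocentre is formed.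

**Step 3**
Reactants: 8 the chromenol; 9 tert-butyl 2-methylbut-3-en-2-yl carbonate
Product: 10 tert-butyl(4-{2-[2,2-dimethyl-5-(2-methylbut-3-en-2-yloxy)-2H-chromen-7-yl]ethyl}phenoxy)dimethylsilane
Conditions: 9 (1.5 equiv), Pd(PPh3)4 (5 mol%), degassed THF, 0 °C, 2 h
Reagents that add atoms: tert-butyl 2-methylbut-3-en-2-yl carbonate (9), C=CC(C)(C)OC(=O)OC(C)(C)C
Why: In this Tsuji–Trost O-allylation, zerovalent palladium ionises the tertiary allylic carbonate (losing CO2 and tert-butoxide, which deprotonates the only free phenol), and the phenoxide attacks the more substituted terminus of the π-allyl complex at low temperature to give the kinetic tertiary (reverse-prenyl) ether.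

**Step 4**
Reactants: 10 the 1,1-dimethylallyl aryl ether
Product: 12 7-[2-(4-{[tert-butyl(dimethyl)silyl]oxy}phenyl)ethyl]-2,2-dimethyl-6-(3-methylbut-2-en-1-yl)-2H-chromen-5-ol, via 6-prenyl cyclohexadienone 11 (not isolated)
Conditions: degassed toluene, 110 °C, sealed tube, 8 h (base-washed glassware)
Reagents that add atoms: none
Why: The aromatic Claisen [3,3]-sigmatropic rearrangement transfers the allyl unit with allylic inversion to C6, the only ortho carbon bearing hydrogen (the other is the ring-fusion carbon C4a), so the 1,1-dimethylallyl ether becomes a normal prenyl group and the dienone tautomerises to the phenol, erasing its transient sp3 centre.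

**Step 5**
Reactants: 12 the silyl-protected prenyl chromenol
Product: 13 7-[2-(4-hydroxyphenyl)ethyl]-2,2-dimethyl-6-(3-methylbut-2-en-1-yl)-2H-chromen-5-ol (target)
Conditions: TBAF (1.2 equiv), AcOH (1.2 equiv), THF, 0 °C → rt, 1 h
Reagents that add atoms: none
Why: Fluoride-mediated desilylation of the aryl silyl ether is driven by Si–F bond formation, and the acetic acid buffer keeps the medium near neutral so the ortho-prenyl phenol and chromene are untouched.

**Compound list**
1 | tert-butyldimethyl(4-vinylphenoxy)silane | C=Cc1ccc(O[Si](C)(C)C(C)(C)C)cc1 | starting material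
2 | 9-borabicyclo[3.3.1]nonane (9-BBN) | B1C2CCCC1CCC2 | starting material
3 | 5-bromobenzene-1,3-diol | Oc1cc(O)cc(Br)c1 | starting material
4 | 9-[2-(4-{[tert-butyl(dimethyl)silyl]oxy}phenyl)ethyl]-9-borabicyclo[3.3.1]nonane | CC(C)(C)[Si](C)(C)Oc1ccc(CCB2C3CCCC2CCC3)cc1 | intermediate
5 | 5-[2-(4-{[tert-butyl(dimethyl)silyl]oxy}phenyl)ethyl]benzene-1,3-diol | CC(C)(C)[Si](C)(C)Oc1ccc(CCc2cc(O)cc(O)c2)cc1 | intermediate
6 | 3-methylbut-2-enal | CC(C)=CC=O | starting material
7 | 5-[2-(4-{[tert-butyl(dimethyl)silyl]oxy}phenyl)ethyl]-3-hydroxy-2-(3-methylbut-2-en-1-ylidene)cyclohexa-3,5-dien-1-one | CC(C)=CC=C1C(=O)C=C(CCc2ccc(O[Si](C)(C)C(C)(C)C)cc2)C=C1O | intermediate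
8 | 7-[2-(4-{[tert-butyl(dimethyl)silyl]oxy}phenyl)ethyl]-2,2-dimethyl-2H-chromen-5-ol | CC(C)(C)[Si](C)(C)Oc1ccc(CCc2cc(O)c3C=CC(C)(C)Oc3c2)cc1 | intermediate
9 | tert-butyl 2-methylbut-3-en-2-yl carbonate | C=CC(C)(C)OC(=O)OC(C)(C)C | starting material
10 | tert-butyl(4-{2-[2,2-dimethyl-5-(2-methylbut-3-en-2-yloxy)-2H-chromen-7-yl]ethyl}phenoxy)dimethylsilane | CC(C)(C)[Si](C)(C)Oc1ccc(CCc2cc(OC(C)(C)C=C)c3C=CC(C)(C)Oc3c2)cc1 | intermediate
11 | 7-[2-(4-{[tert-butyl(dimethyl)silyl]oxy}phenyl)ethyl]-2,2-dimethyl-6-(3-methylbut-2-en-1-yl)-2H-chromen-5(6H)-one (racemic transient dienone) | CC(C)=CCC1C(=O)C2=C(OC(C)(C)C=C2)C=C1CCc1ccc(O[Si](C)(C)C(C)(C)C)cc1 | intermediate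
12 | 7-[2-(4-{[tert-butyl(dimethyl)silyl]oxy}phenyl)ethyl]-2,2-dimethyl-6-(3-methylbut-2-en-1-yl)-2H-chromen-5-ol | CC(C)=CCc1c(CCc2ccc(O[Si](C)(C)C(C)(C)C)cc2)cc2c(c1O)C=CC(C)(C)O2 | intermediate
13 | 7-[2-(4-hydroxyphenyl)ethyl]-2,2-dimethyl-6-(3-methylbut-2-en-1-yl)-2H-chromen-5-ol | CC(C)=CCc1c(CCc2ccc(O)cc2)cc2c(c1O)C=CC(C)(C)O2 | target

**Totals**
Total step count: 5. Longest linear sequence: 5 steps (1 → 5 → 8 → 10 → 12 → 13).

**Steps most likely to fail, with fallbacks**

Step 1 is at risk because the aryl silyl ether may be cleaved or scrambled by the basic, phenoxide-rich medium, and the free resorcinol may slow the coupling. The fallback sets out from 1. Heck arylation of 1 with commercial 1,3-bis(benzyloxy)-5-bromobenzene (Pd(OAc)2, P(o-tol)3, Et3N, DMF, 100 °C) gives (E)-{4-[2-(3,5-bis(benzyloxy)phenyl)ethenyl]phenoxy}(tert-butyl)dimethylsilane F1. Hydrogenation over Pd/C (H2 1 atm, EtOAc, rt) saturates the stilbene and removes both benzyl ethers in one operation while the silyl ether survives, and the route is rejoined at 5.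

Step 2 is at risk of attack at the carbon ortho to the side chain (giving the 7-hydroxy-5-substituted isomer) and of double chromenylation. The fallback sets out from 5. MOMCl/iPr2NEt (CH2Cl2, 0 °C → rt) gives the bis(methoxymethyl) ether F2. n-BuLi (THF, 0 °C) lithiates only between the two MOM ethers to give the aryllithium F3, which adds to 6 at −78 °C; a water quench gives the allylic carbinol F4. Catalytic HCl in MeOH at 40 °C removes both MOM groups, ionises the carbinol to the same ortho-quinone methide 7 and lets it close, rejoining the route at 8 with the regiochemistry fixed by the lithiation.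

Step 4 is at risk because C6 is flanked by the phenethyl chain, so the rearrangement may stall, lose isoprene back to 8, or divert through C4a to C8. The fallback sets out from 8 and bypasses 10. NaH in toluene gives the sodium phenoxide F5. In this non-polar medium its tight ion pair is alkylated on carbon ortho to oxygen by prenyl bromide (1-bromo-3-methylbut-2-ene, toluene, rt → 50 °C), and the route is rejoined directly at 12.

**Further compounds**
F1 | step 1 | (E)-{4-[2-(3,5-bis(benzyloxy)phenyl)ethenyl]phenoxy}(tert-butyl)dimethylsilane | CC(C)(C)[Si](C)(C)Oc1ccc(/C=C/c2cc(OCc3ccccc3)cc(OCc3ccccc3)c2)cc1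
F2 | step 2 | {4-[2-(3,5-bis(methoxymethoxy)phenyl)ethyl]phenoxy}(tert-butyl)dimethylsilane | CC(C)(C)[Si](C)(C)Oc1ccc(CCc2cc(OCOC)cc(OCOC)c2)cc1
F3 | step 2 | {2,6-bis(methoxymethoxy)-4-[2-(4-{[tert-butyl(dimethyl)silyl]oxy}phenyl)ethyl]phenyl}lithium | [Li]c1c(OCOC)cc(CCc2ccc(O[Si](C)(C)C(C)(C)C)cc2)cc1OCOC
F4 | step 2 | 1-{2,6-bis(methoxymethoxy)-4-[2-(4-{[tert-butyl(dimethyl)silyl]oxy}phenyl)ethyl]phenyl}-3-methylbut-2-en-1-ol (racemic) | CC(C)=CC(O)c1c(OCOC)cc(CCc2ccc(O[Si](C)(C)C(C)(C)C)cc2)cc1OCOC
F5 | step 4 | sodium 7-[2-(4-{[tert-butyl(dimethyl)silyl]oxy}phenyl)ethyl]-2,2-dimethyl-2H-chromen-5-olate | CC(C)(C)[Si](C)(C)Oc1ccc(CCc2cc([O-])c3C=CC(C)(C)Oc3c2)cc1.[Na+]
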